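**Plan**
- Retrosynthesis: the side-chain diene goes back to a C13 alkyne (enyne metathesis with ethylene), the alkyne to a C8–O–C13 lactol; C5–H and C8–O go back to a ring B 5,7-diene; ring B is then cut at C9–C10 and C6–C7 into ring A enal 10 (C1–C6, C10, C18–C20) and phosphonate acid 13 (C7–C9, C11–C13, C17).
- Enabling feature: in ring B, H-9 and the C10 methyl lie on the same face (side chain at C9 anti to the angular methyl), and C5–C8 can all be sp2. This is the imprint of a thermal disrotatory 6π closure of a C10=C5–C6=C7–C8=C9 triene.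
- Forward: ring A from (R)-carvone; one flask joins C6=C7 by olefination, turns it Z with light and closes C9–C10 by heat (ring B); then C8–O by iodolactonization, C5–H by directed hydrogenation, side chain by alkyne homologation and enyne metathesis.
- Stereochemistry: C3 from carvone; C4 by aldol anti to the isopropenyl group; C10 by the acetonide-locked chair of ring A; C9 by disrotation; C8 by the carboxylate tethered at C9; C5 by hydroxyl-directed hydrogenation.

Key step: step 8

Remark: atoms are numbered as in the labdane skeleton (C1–C10 decalin, C11–C16 side chain, C17 on C8, C18 the CH2O carbon and C19 the methyl on C4, C20 on C10); α means below and β above the plane in the usual drawing. Compound 13 may be used as its E/Z mixture, because step 8 equilibrates the C8=C9 geometry.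

Step 1
Reactants: 1 (R)-(−)-carvone
Product: 2 trans-6-methylcarvone
Conditions: LiN(i-Pr)2, THF, −78 °C; MeI, −78→0 °C
Reagents that add atoms: iodomethane, CI
Why: Kinetic deprotonation at C6 gives the cross-conjugated lithium enolate, which is methylated (enolate alkylation) mainly anti to the isopropenyl group; this centre is planarized again in step 2.

Step 2
Reactants: 2 trans-6-methylcarvone
Product: 3 6-(hydroxymethyl)-6-methylcarvone
Conditions: LiN(i-Pr)2, THF, −78 °C; CH2O (gas, from cracked paraformaldehyde); then H2O
Reagents that add atoms: formaldehyde, C=O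
Why: Aldol addition of the fully substituted enolate to monomeric formaldehyde should occur anti to the neighbouring isopropenyl group, which sets the quaternary C4 with CH2OH trans and CH3 cis to the future C3 oxygen.

Step 3
Reactants: 3 6-(hydroxymethyl)-6-methylcarvone
Product: 5 diacetate enone, via methoxy hydroperoxide 4 (not isolated)
Conditions: O3, CH2Cl2–MeOH, −78 °C (Sudan red end point); then Ac2O, Et3N, DMAP, 0→25 °C
Reagents that add atoms: ozone, [O-][O+]=O; methanol, CO; acetic anhydride, CC(=O)OC(C)=O
Why: Ozone should cleave the electron-rich isopropenyl alkene in preference to the enone, and the peracetate of the α-methoxy hydroperoxide undergoes Criegee rearrangement with retention, which turns the isopropenyl group into the C3 acetate; the primary alcohol is acetylated in the same flask.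

Step 4
Reactants: 5 diacetate enone
Product: 7 enol triflate diacetate, via lithium enolate 6 (not isolated)
Conditions: LiBH(s-Bu)3, THF, −78 °C; then PhNTf2, −78→0 °C
Reagents that add atoms: N-phenylbis(trifluoromethanesulfonimide), O=S(=O)(N(c1ccccc1)S(=O)(=O)C(F)(F)F)C(F)(F)F
Why: Conjugate hydride reduction of the enone gives a single enolate regioisomer (C4 is quaternary), and O-triflation fixes the tetrasubstituted C5=C10 alkene; no stereocentre is formed.

Step 5
Reactants: 7 enol triflate diacetate
Product: 9 acetonide enol triflate, via diol enol triflate 8 (not isolated)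
Conditions: K2CO3 (cat.), MeOH, 0 °C; then Me2C(OMe)2, PPTS, CH2Cl2, 25 °C
Reagents that add atoms: 2,2-dimethoxypropane, COC(C)(C)OC
Why: Methanolysis of both acetates followed by acid-catalysed ketalization gives the trans-fused 1,3-dioxane (O-3 and C18 both equatorial), which locks ring A in one chair for step 8; the configuration is unchanged.

Step 6
Reactants: 9 acetonide enol triflate
Product: 10 ring A enal (fragment 1)
Conditions: Pd(PPh3)4 (5 mol %), CO (1 atm), Bu3SnH (slow addition), THF, 50 °C
Reagents that add atoms: carbon monoxide, [C-]#[O+]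
Why: Palladium-catalysed reductive carbonylation (formylation) of the enol triflate: oxidative addition to zerovalent palladium, CO insertion and hydride transfer from tin give the conjugated aldehyde C6.

Step 7
Reactants: 11 pent-4-enoic acid; 12 diethyl (2-methylallyl)phosphonate
Product: 13 (E)-6-(diethoxyphosphoryl)-5-methylhex-4-enoic acid (fragment 2)
Conditions: second-generation Hoveyda–Grubbs catalyst (5 mol %), 12 (3 equiv), CH2Cl2, 40 °C
Reagents that add atoms: none
Why: Olefin cross-metathesis of a terminal alkene with a 1,1-disubstituted alkene should give the trisubstituted cross product, mainly E; the geometry need not be pure.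

Step 8
Reactants: 10 ring A enal (fragment 1); 13 phosphonate acid (fragment 2)
Product: 16 ring B cyclohexadiene acid, via (6E)-triene acid 14 (not isolated), via (6Z)-triene acid 15 (not isolated)
Conditions: 13, LiN(i-Pr)2 (2.1 equiv), THF–DMPU, −78 °C; 10, −78→45 °C; AcOH; toluene, benzanthrone (5 mol %), 405 nm LEDs, 25 °C; then 110 °C, dark
Reagents that add atoms: none
Why: The lithiated allylic phosphonate of 13 (as its carboxylate dianion) adds to aldehyde 10 and loses diethyl phosphate (Horner–Wadsworth–Emmons) to form C6=C7; triplet energy transfer from benzanthrone then turns the planar (6E)-triene 14 into the twisted (6Z)-triene 15, which is a poorer energy acceptor and should accumulate, and heating closes 15 by thermal disrotatory 6π-electrocyclization between the triene termini C10 and C9, which forms C9–C10 and ring B as a cyclohexa-1,3-diene. The closest known reactions are the sensitized one-way E-to-Z isomerization of β-ionylidene trienes and the thermal closure of previtamin D to pyro- and isopyrocalciferol, which also joins a methyl-bearing ring carbon to the far triene terminus. C9 relative to C10 follows from disrotation: the C10 methyl (held cis to C6 by ring A) and H-9 of the (8E) alkene are the two inside groups and end on the same face, so the C9 side chain is anti to the angular methyl. The absolute sense at C10 comes from the trans-fused acetonide, which holds ring A in the chair with O-3 and C18 equatorial; C9 can bond only in the equatorial direction of C10, so the C10 methyl turns axial on the face of the axial C4 methyl. The step needs this face selectivity and a funnel through one isomer: only the (6Z,8E)-triene has hydrogen as its second inside group, and the 8Z isomers should be returned to it by light and by reversible hydrogen shifts.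

Step 9
Reactants: 16 ring B cyclohexadiene acid
Product: 17 iodo δ-lactone
Conditions: I2, NaHCO3, MeCN–H2O, 0 °C, dark
Reagents that add atoms: iodine, II
Why: Iodolactonization in the 6-exo mode: the carboxylate tethered to the β face of C9 attacks the tertiary C8 on that face, so C8–O is cis to the side chain and iodine enters anti at C7.

Step 10
Reactants: 17 iodo δ-lactone
Product: 18 Δ5 8,13-diol
Conditions: LiAlH4, THF, 0→25 °C
Reagents that add atoms: none
Why: Hydride reduction takes the lactone to the primary alcohol and the tertiary alkoxide and should replace the allylic iodide at C7 by hydrogen; C8 and C9 are not touched.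

Step 11
Reactants: 18 Δ5 8,13-diol
Product: 19 trans-decalin 8,13-diol
Conditions: [Ir(cod)(PCy3)(py)]PF6 (5 mol %), H2 (1 atm), CH2Cl2, 25 °C
Reagents that add atoms: none
Why: Hydroxyl-directed homogeneous hydrogenation: iridium bound to the homoallylic 8β-OH should deliver hydrogen to the β face of the hindered C5=C6 alkene, which places H-5 anti to the C10 methyl (trans ring fusion).

Step 12
Reactants: 19 trans-decalin 8,13-diol
Product: 20 C8–O–C13 lactol
Conditions: Dess–Martin periodinane, NaHCO3, CH2Cl2, 0 °C
Reagents that add atoms: none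
Why: Dess–Martin oxidation of the primary alcohol gives the aldehyde, which the tertiary 8-OH captures as the six-membered lactol (anomeric mixture, no defined new centre).

Step 13
Reactants: 20 C8–O–C13 lactol
Product: 21 acetonide alkynol
Conditions: MeC(O)C(N2)P(O)(OMe)2, K2CO3, MeOH, 0→25 °C
Reagents that add atoms: dimethyl (1-diazo-2-oxopropyl)phosphonate, COP(=O)(OC)C(=[N+]=[N-])C(C)=O
Why: Ohira–Bestmann (Seyferth–Gilbert) homologation acts on the open hydroxy aldehyde form of the lactol and gives the terminal alkyne C13≡C14 with the free 8-OH.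

Step 14
Reactants: 21 acetonide alkynol
Product: 22 alkyne triol
Conditions: PPTS, MeOH, 40 °C
Reagents that add atoms: none
Why: Acid-catalysed transketalization removes the acetonide under conditions that the tertiary alcohol and the alkyne should survive.

Step 15
Reactants: 22 alkyne triol
Product: 23 alkyne 3,18-diacetate
Conditions: Ac2O, pyridine, DMAP (cat.), 25 °C
Reagents that add atoms: acetic anhydride, CC(=O)OC(C)=O
Why: DMAP-catalysed acetylation esterifies the primary and the secondary hydroxyl, while the hindered tertiary 8-OH should stay free.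

Step 16
Reactants: 23 alkyne 3,18-diacetate
Product: 24 alkyne 3-acetate
Conditions: Candida antarctica lipase B (immobilized), n-BuOH, t-BuOMe, 40 °C
Reagents that add atoms: none
Why: Lipase-catalysed alcoholysis should remove the primary acetate and leave the hindered secondary acetate next to the quaternary C4, under neutral conditions that disfavour acyl migration.

Step 17
Reactants: 24 alkyne 3-acetate
Product: 25 target compound
Conditions: second-generation Grubbs catalyst (5 mol %), ethylene (1 atm), CH2Cl2, 40 °C
Reagents that add atoms: ethylene, C=C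
Why: Enyne cross-metathesis of the terminal alkyne with ethylene gives the 2-substituted buta-1,3-diene in the last step, so the sensitive diene meets no further reagent.

**Compound list**
1 | (R)-(−)-carvone, (5R)-2-methyl-5-(prop-1-en-2-yl)cyclohex-2-en-1-one | O=C1C(C)=CC[C@@H](C(C)=C)C1 | starting material
2 | trans-6-methylcarvone, (5R,6S)-2,6-dimethyl-5-(prop-1-en-2-yl)cyclohex-2-en-1-one (major epimer, methyl anti to isopropenyl) | O=C1C(C)=CC[C@@H](C(C)=C)[C@@H]1C | intermediate
3 | 6-(hydroxymethyl)-6-methylcarvone, (5S,6R)-6-(hydroxymethyl)-2,6-dimethyl-5-(prop-1-en-2-yl)cyclohex-2-en-1-one (CH2OH anti, CH3 syn to isopropenyl) | O=C1C(C)=CC[C@@H](C(C)=C)[C@]1(C)CO | intermediate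
4 | methoxy hydroperoxide: 5-(1-hydroperoxy-1-methoxyethyl)-6-(hydroxymethyl)-2,6-dimethylcyclohex-2-en-1-one, ring configuration of 3, mixture at the peroxy carbon | O=C1C(C)=CC[C@@H](C(C)(OC)OO)[C@]1(C)CO | intermediate
5 | diacetate enone: 5-acetoxy-6-(acetoxymethyl)-2,6-dimethylcyclohex-2-en-1-one, acetoxy syn to the 6-methyl, configuration retained from 3 | O=C1C(C)=CC[C@@H](OC(C)=O)[C@]1(C)COC(C)=O | intermediate
6 | lithium enolate of the saturated ketone from 5 (enolate carbon C10, configuration of 5) | [Li+].[O-]C1=C(C)CC[C@@H](OC(C)=O)[C@]1(C)COC(C)=O | intermediate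
7 | enol triflate diacetate: 5-acetoxy-6-(acetoxymethyl)-2,6-dimethylcyclohex-1-en-1-yl trifluoromethanesulfonate, configuration of 5 | O=S(=O)(OC1=C(C)CC[C@@H](OC(C)=O)[C@]1(C)COC(C)=O)C(F)(F)F | intermediate
8 | diol enol triflate: 5-hydroxy-6-(hydroxymethyl)-2,6-dimethylcyclohex-1-en-1-yl trifluoromethanesulfonate, configuration of 5 | O=S(=O)(OC1=C(C)CC[C@@H](O)[C@]1(C)CO)C(F)(F)F | intermediate
9 | acetonide enol triflate: trans-fused 2,2,4a,6-tetramethyl-4a,7,8,8a-tetrahydro-4H-benzo[d][1,3]dioxin-5-yl trifluoromethanesulfonate (4a-methyl axial, ring oxygen at 8a equatorial) | O=S(=O)(OC1=C(C)CC[C@H]2OC(C)(C)OC[C@]12C)C(F)(F)F | intermediate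
10 | ring A enal (fragment 1): trans-fused 2,2,4a,6-tetramethyl-4a,7,8,8a-tetrahydro-4H-benzo[d][1,3]dioxine-5-carbaldehyde; labdane C1–C6, C10, C18–C20 with 3α-O, 4α-CH3, 4β-CH2O | O=CC1=C(C)CC[C@H]2OC(C)(C)OC[C@]12C | intermediate
11 | pent-4-enoic acid | C=CCCC(=O)O | starting material
12 | diethyl (2-methylallyl)phosphonate | CCOP(=O)(CC(C)=C)OCC | starting material
13 | (E)-6-(diethoxyphosphoryl)-5-methylhex-4-enoic acid (fragment 2; C7–C9, C11–C13, C17) | CCOP(=O)(C/C(C)=C/CCC(=O)O)OCC | intermediate
14 | (6E)-triene acid: (4E,6E)-5-methyl-7-(ring A of 10)hepta-4,6-dienoic acid | OC(=O)CC/C=C(C)/C=C/C1=C(C)CC[C@H]2OC(C)(C)OC[C@]12C | intermediate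
15 | (6Z)-triene acid: (4E,6Z)-5-methyl-7-(ring A of 10)hepta-4,6-dienoic acid | OC(=O)CC/C=C(C)/C=C\C1=C(C)CC[C@H]2OC(C)(C)OC[C@]12C | intermediate
16 | ring B cyclohexadiene acid: 3α,18-O-isopropylidene 5,7-diene with 10α-CH3, 9α-H and 9β-CH2CH2CO2H | OC(=O)CC[C@@H]1[C@]2(C)CC[C@H]3OC(C)(C)OC[C@]3(C)C2=CC=C1C | intermediate
17 | iodo δ-lactone: 7α-iodo, 8β-O–C13(=O) lactone (cis-fused at C8–C9), 8α-CH3, Δ5, ring A acetonide | O=C1CC[C@@H]2[C@]3(C)CC[C@H]4OC(C)(C)OC[C@]4(C)C3=C[C@@H](I)[C@]2(C)O1 | intermediate
18 | Δ5 8,13-diol: 8β-OH, 8α-CH3, 9β-(3-hydroxypropyl), C5=C6, ring A acetonide | OCCC[C@@H]1[C@]2(C)CC[C@H]3OC(C)(C)OC[C@]3(C)C2=CC[C@]1(C)O | intermediate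
19 | trans-decalin 8,13-diol: as 18 with 5β-H (trans to the 10α-CH3) | OCCC[C@@H]1[C@]2(C)CC[C@H]3OC(C)(C)OC[C@]3(C)[C@H]2CC[C@]1(C)O | intermediate
20 | C8–O–C13 lactol (anomeric mixture) of the 13-aldehyde from 19 | OC1CC[C@@H]2[C@]3(C)CC[C@H]4OC(C)(C)OC[C@]4(C)[C@H]3CC[C@]2(C)O1 | intermediate
21 | acetonide alkynol: 9β-(but-3-ynyl), 8β-OH, ring A acetonide | C#CCC[C@@H]1[C@]2(C)CC[C@H]3OC(C)(C)OC[C@]3(C)[C@H]2CC[C@]1(C)O | intermediate
22 | alkyne triol: 3α-OH, 4β-CH2OH, 8β-OH, 9β-(but-3-ynyl) | C#CCC[C@@H]1[C@]2(C)CC[C@@H](O)[C@](C)(CO)[C@H]2CC[C@]1(C)O | intermediate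
23 | alkyne 3,18-diacetate, 8β-OH free | C#CCC[C@@H]1[C@]2(C)CC[C@@H](OC(C)=O)[C@](C)(COC(C)=O)[C@H]2CC[C@]1(C)O | intermediate
24 | alkyne 3-acetate, 18-OH and 8β-OH free | C#CCC[C@@H]1[C@]2(C)CC[C@@H](OC(C)=O)[C@](C)(CO)[C@H]2CC[C@]1(C)O | intermediate
25 | target: 3α-acetoxy-18-hydroxy-8β-hydroxy trans-decalin with 9β-(3-methylenepent-4-enyl), 9α-H, 10α-CH3 | C=CC(=C)CC[C@@H]1[C@]2(C)CC[C@@H](OC(C)=O)[C@](C)(CO)[C@H]2CC[C@]1(C)O | target

**Count and risks**
Total steps: 17. Longest linear sequence: 16 (steps 1–6 and 8–17, from (R)-carvone).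

Step 8. The triene may be lost among unproductive isomers: incomplete E-to-Z transfer, hydrogen-shift isomers that do not return, or sensitized decay of the cyclohexadiene; the facial bias of the locked chair may also be weaker than argued. The fallback sets out from 10 and comes back at 16. Stork–Zhao olefination of 10 with Ph3P=CHI gives the (Z)-iodovinyl diene F1. Negishi coupling of F1 with the (E)-alkenylzinc reagent made from methyl hex-4-ynoate (Cp2Zr(H)Cl, then ZnCl2; Pd(PPh3)4, 25 °C) gives the geometrically defined (4E,6Z)-triene methyl ester F2, which needs no light. Heating F2 in toluene closes it to the cyclohexadiene methyl ester F3, and LiOH in THF–water gives 16.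

Step 10. Hydride delivery may lose regiocontrol: attack at C5 in the SN2' sense, or ionization and elimination of the allylic iodide. The fallback sets out from 17 and comes back at 18. K2CO3 in methanol opens the lactone, and the C8 alkoxide displaces iodide to give the 7β,8β-epoxy Δ5 methyl ester F4. Hydrogenolysis of this vinyl epoxide with Pd2(dba)3, PBu3 and HCO2H–Et3N places hydride at the allylic carbon C7 and gives the 8β-hydroxy Δ5 methyl ester F5. LiAlH4 then reduces the ester to 18.

Step 11. Face selectivity may be poor, or the catalyst may not turn over at the hindered trisubstituted alkene if the diol holds the iridium. The fallback sets out from 18 and comes back at 19 without a new compound: hydrogen-atom-transfer hydrogenation (Mn(dpm)3, PhSiH3, t-BuOOH, i-PrOH), in which the tertiary C5 radical takes up hydrogen under thermodynamic control of the ring fusion and should give the trans-decalin 19.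

**Further compounds**
F1 | step 8 | (Z)-iodovinyl diene: trans-fused 5-[(Z)-2-iodovinyl]-2,2,4a,6-tetramethyl-4a,7,8,8a-tetrahydro-4H-benzo[d][1,3]dioxine | I/C=C\C1=C(C)CC[C@H]2OC(C)(C)OC[C@]12C
F2 | step 8 | (4E,6Z)-triene methyl ester, methyl ester of 15 | COC(=O)CC/C=C(C)/C=C\C1=C(C)CC[C@H]2OC(C)(C)OC[C@]12C
F3 | step 8 | cyclohexadiene methyl ester, methyl ester of 16 | COC(=O)CC[C@@H]1[C@]2(C)CC[C@H]3OC(C)(C)OC[C@]3(C)C2=CC=C1C
F4 | step 10 | 7β,8β-epoxy Δ5 methyl ester | COC(=O)CC[C@@H]1[C@]2(C)CC[C@H]3OC(C)(C)OC[C@]3(C)C2=C[C@@H]4O[C@]14C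
F5 | step 10 | 8β-hydroxy Δ5 methyl ester | COC(=O)CC[C@@H]1[C@]2(C)CC[C@H]3OC(C)(C)OC[C@]3(C)C2=CC[C@]1(C)O
F0 | step 11 | none | none
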